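Ring A is disconnected across C1–C2 and C3–C4 into a cyclobutenone and an acyl ynol ether. The step exploits the substitution of ring A: a cyclohexa-2,4-dienone whose C1 carbonyl lies between the butyryl-bearing C2 and the quaternary C6 (CMe2), with oxygen on C3 and C5 and the methylene bridge on C4. A dienylketene closing onto a CMe2 terminus gives exactly this non-aromatisable pattern. One thermal cascade (4π opening, [2+2] cycloaddition, 4π opening, 6π closure) should assemble the fully substituted ring A. The precursor is a 3-ethoxy-4,4-dimethylcyclobutenone bearing at C2 the methylene-linked ring B, itself masked as a bis(enol ethyl ether); its partner is 1-ethoxyhex-1-yn-3-one.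

Key step: step 8

Assumption: ring B and its precursors are drawn in the tautomer used for the target; the threefold O-ethylation of step 6 is taken to cap the two ring B oxygens that flank the bridge carbon, and a regioisomeric ring B enol ether, should it form, would be an equally inert spectator that converges on the same triketone in step 9.

Step 1
Reactants: 1 2,4,6-trihydroxyacetophenone
Product: 2 acetylfilicinic acid (2-acetyl-3,5-dihydroxy-6,6-dimethylcyclohexa-2,4-dien-1-one)
Conditions: MeI (2.2 equiv), NaOMe (3.2 equiv), MeOH, 0 °C to rt
Reagents that add atoms: iodomethane, CI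
Why: Alkylative dearomatisation of an acylphloroglucinol (base-mediated C-methylation): the polyanion is methylated on ring carbon and the second methyl should enter at the carbon that already bears one, which locks the ring as the non-aromatic gem-dimethyl triketone; no stereocentre is formed.

Step 2
Reactants: 2 acetylfilicinic acid
Product: 3 Mannich base 2-acetyl-4-[(dimethylamino)methyl]-3,5-dihydroxy-6,6-dimethylcyclohexa-2,4-dien-1-one
Conditions: Eschenmoser's salt (1.1 equiv), Et3N (1.0 equiv), CH2Cl2, 0 °C to rt
Reagents that add atoms: Eschenmoser's salt (N,N-dimethylmethyleneiminium iodide), C=[N+](C)C.[I-]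
Why: Mannich reaction: the iminium ion is attacked by C4, the only unsubstituted and strongly nucleophilic ring carbon of the vinylogous acid, and the inner-salt product should not eliminate at room temperature.

Step 3
Reactants: 4 isobutyryl chloride; 5 ethoxyacetylene
Product: 7 3-ethoxy-4,4-dimethylcyclobut-2-en-1-one, via dimethylketene 6 (not isolated)
Conditions: Et3N, CH2Cl2, 0 °C to reflux
Reagents that add atoms: none
Why: Dehydrochlorination gives dimethylketene 6, which undergoes the thermal [2+2] ketene–ynol ether cycloaddition with its carbonyl carbon bonding to the unsubstituted, nucleophilic alkyne carbon, so the ethoxy group ends up next to the CMe2 carbon.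

Step 4
Reactants: 7 3-ethoxy-4,4-dimethylcyclobut-2-en-1-one
Product: 8 3-hydroxy-4,4-dimethylcyclobut-2-en-1-one (enol of 2,2-dimethylcyclobutane-1,3-dione)
Conditions: 1 M aq. HCl, THF, rt
Reagents that add atoms: water, O
Why: Acid hydrolysis of a vinylogous ester (conjugate addition of water, loss of ethanol) gives the strongly acidic enol, and room temperature avoids hydrolytic opening of the four-membered ring.

Step 5
Reactants: 3 Mannich base; 8 3-hydroxy-4,4-dimethylcyclobut-2-en-1-one
Product: 10 2-acetyl-3,5-dihydroxy-4-[(2-hydroxy-3,3-dimethyl-4-oxocyclobut-1-en-1-yl)methyl]-6,6-dimethylcyclohexa-2,4-dien-1-one, via methylidene trione 9 (not isolated)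
Conditions: 8 (2.5 equiv), MeCN, 70 °C; dilute aq. HCl work-up
Reagents that add atoms: none
Why: Mannich-base alkylation: thermal loss of dimethylamine from 3 gives the methylidene trione 9, to which C2 of the cyclic 1,3-dione enol 8 adds in a Michael addition, the standard way to join two different acidic rings through a methylene group; the excess of acidic 8 should outcompete self-capture of 9 and hold the amine as its salt.

Step 6
Reactants: 10 methylene-linked triol
Product: 11 2-acetyl-3,5-diethoxy-4-[(2-ethoxy-3,3-dimethyl-4-oxocyclobut-1-en-1-yl)methyl]-6,6-dimethylcyclohexa-2,4-dien-1-one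
Conditions: Et3O·BF4 (3.6 equiv), iPr2NEt (4 equiv), CH2Cl2, 0 °C to rt
Reagents that add atoms: triethyloxonium tetrafluoroborate, CC[O+](CC)CC.F[B-](F)(F)F
Why: O-Alkylation of three strongly acidic enols by a hard oxonium electrophile, which favours oxygen over carbon; the four-membered ring gives a single enol ether by symmetry, and capping both ring B oxygens next to the bridge removes every hydroxyl that could trap a ketene or protonate the ynol ether in step 8.

Step 7
Reactants: 5 ethoxyacetylene; 12 N-methoxy-N-methylbutanamide
Product: 15 1-ethoxyhex-1-yn-3-one, via lithium ethoxyacetylide 13 (not isolated), via tetrahedral lithium adduct 14 (not isolated)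
Conditions: n-BuLi, THF, −78 °C; then 12, −78 to −20 °C; inverse quench into cold dilute aq. HCl, Et2O
Reagents that add atoms: none
Why: Weinreb ketone synthesis: the lithium acetylide adds once, the chelated adduct 14 survives until the quench so no tertiary alcohol forms, and the acidic inverse quench keeps the released amine protonated so that it cannot add to the ynone.

Step 8
Reactants: 11 cyclobutenone precursor; 15 1-ethoxyhex-1-yn-3-one
Product: 19 tetra-O-ethyl ether of the target (2-acetyl-4-[(5-butanoyl-2,6-diethoxy-3,3-dimethyl-4-oxocyclohexa-1,5-dien-1-yl)methyl]-3,5-diethoxy-6,6-dimethylcyclohexa-2,4-dien-1-one), via vinylketene 16 (not isolated), via alkenylcyclobutenone 17 (not isolated), via dienylketene 18 (not isolated)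
Conditions: 15 (3 equiv, added in three portions), PhMe (1 M in 11, degassed), 110 °C, sealed tube, argon
Reagents that add atoms: none
Why: Proposed new method: heating should cleave the C1–C4 bond of cyclobutenone 11 in a 4π electrocyclic opening to vinylketene 16, whose ketene carbon is attacked by the butyryl-bearing alkyne carbon of 15 while its α-carbon bonds to the ethoxy-bearing alkyne carbon, a [2+2] cycloaddition that gives 4-alkenylcyclobutenone 17; a second 4π opening leads to dienylketene 18, and bonding of its ketene carbon to the CMe2 terminus delivers 19. The closest known reaction type is the Danheiser benzannulation of cyclobutenones with alkoxyalkynes, combined with the thermal closure of dienylketenes to 6,6-disubstituted cyclohexa-2,4-dienones; a 3-alkoxy-4,4-dialkylcyclobutenone and an acyl-substituted ynol ether have not been used in it. Ring A closes by a thermal disrotatory 6π electrocyclisation, C1 (ketene carbon) to C6. No stereocentre is created in 19, and the quaternary centre of 17 is racemic and is destroyed in the next ring opening. Two selectivities are needed: the [2+2] regiochemistry, secured by the ethoxy group, which leaves the acyl-bearing carbon as the nucleophilic end of the alkyne, and inward rotation of the alkenyl group when 17 opens, secured because ring opening is reversible and only the cis-dienylketene is drained by the 6π closure. The quaternary C6 cannot lose a proton, so the dienone cannot tautomerise to a phenol and ring A is kept at the oxidation level of the target.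

Step 9
Reactants: 19 tetra-O-ethyl ether of the target
Product: 20 target (2-acetyl-4-[(5-butanoyl-2,6-dihydroxy-3,3-dimethyl-4-oxocyclohexa-1,5-dien-1-yl)methyl]-3,5-dihydroxy-6,6-dimethylcyclohexa-2,4-dien-1-one)
Conditions: 2 M aq. HCl, THF, 50 °C
Reagents that add atoms: water, O
Why: Acid hydrolysis of four vinylogous-ester enol ethers (protonation on carbon or conjugate addition of water, then loss of ethanol) should return the enolised triketones of both rings; acid is chosen over base because methylene-bis(acylfilicinic acids) scramble at the bridge in alkali.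

Compound list (RBCH2 = (5-acetyl-2,6-diethoxy-3,3-dimethyl-4-oxocyclohexa-1,5-dien-1-yl)methyl)

1 | 2,4,6-trihydroxyacetophenone | CC(=O)c1c(O)cc(O)cc1O | starting material
2 | acetylfilicinic acid (2-acetyl-3,5-dihydroxy-6,6-dimethylcyclohexa-2,4-dien-1-one) | CC(=O)C1=C(O)C=C(O)C(C)(C)C1=O | intermediate
3 | 2-acetyl-4-[(dimethylamino)methyl]-3,5-dihydroxy-6,6-dimethylcyclohexa-2,4-dien-1-one | CC(=O)C1=C(O)C(CN(C)C)=C(O)C(C)(C)C1=O | intermediate
4 | isobutyryl chloride | CC(C)C(=O)Cl | starting material
5 | ethoxyacetylene | CCOC#C | starting material
6 | dimethylketene | CC(C)=C=O | intermediate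
7 | 3-ethoxy-4,4-dimethylcyclobut-2-en-1-one | CCOC1=CC(=O)C1(C)C | intermediate
8 | 3-hydroxy-4,4-dimethylcyclobut-2-en-1-one | OC1=CC(=O)C1(C)C | intermediate
9 | 2-acetyl-3-hydroxy-6,6-dimethyl-4-methylidenecyclohex-2-ene-1,5-dione | CC(=O)C1=C(O)C(=C)C(=O)C(C)(C)C1=O | intermediate
10 | 2-acetyl-3,5-dihydroxy-4-[(2-hydroxy-3,3-dimethyl-4-oxocyclobut-1-en-1-yl)methyl]-6,6-dimethylcyclohexa-2,4-dien-1-one | CC(=O)C1=C(O)C(CC2=C(O)C(C)(C)C2=O)=C(O)C(C)(C)C1=O | intermediate
11 | 2-acetyl-3,5-diethoxy-4-[(2-ethoxy-3,3-dimethyl-4-oxocyclobut-1-en-1-yl)methyl]-6,6-dimethylcyclohexa-2,4-dien-1-one | CCOC1=C(CC2=C(OCC)C(C)(C)C(=O)C(C(C)=O)=C2OCC)C(=O)C1(C)C | intermediate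
12 | N-methoxy-N-methylbutanamide | CCCC(=O)N(C)OC | starting material
13 | lithium ethoxyacetylide | CCOC#C[Li] | intermediate
14 | lithium 1-ethoxy-3-[methoxy(methyl)amino]hex-1-yn-3-olate (racemic, transient) | CCCC(O[Li])(C#COCC)N(C)OC | intermediate
15 | 1-ethoxyhex-1-yn-3-one | CCOC#CC(=O)CCC | intermediate
16 | 3-ethoxy-4-methyl-2-(RBCH2)penta-1,3-dien-1-one | CCOC(=C(C)C)C(=C=O)CC1=C(OCC)C(C)(C)C(=O)C(C(C)=O)=C1OCC | intermediate
17 | racemic 2-butanoyl-3-ethoxy-4-(1-ethoxy-2-methylprop-1-en-1-yl)-4-(RBCH2)cyclobut-2-en-1-one | CCCC(=O)C1=C(OCC)C(CC2=C(OCC)C(C)(C)C(=O)C(C(C)=O)=C2OCC)(C(OCC)=C(C)C)C1=O | intermediate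
18 | (3E)-2-butanoyl-3,5-diethoxy-6-methyl-4-(RBCH2)hepta-1,3,5-trien-1-one (C2 and C5 cis across C3=C4) | CCCC(=O)C(=C=O)/C(OCC)=C(\C(OCC)=C(C)C)CC1=C(OCC)C(C)(C)C(=O)C(C(C)=O)=C1OCC | intermediate
19 | 2-acetyl-4-[(5-butanoyl-2,6-diethoxy-3,3-dimethyl-4-oxocyclohexa-1,5-dien-1-yl)methyl]-3,5-diethoxy-6,6-dimethylcyclohexa-2,4-dien-1-one | CCCC(=O)C1=C(OCC)C(CC2=C(OCC)C(C)(C)C(=O)C(C(C)=O)=C2OCC)=C(OCC)C(C)(C)C1=O | intermediate
20 | 2-acetyl-4-[(5-butanoyl-2,6-dihydroxy-3,3-dimethyl-4-oxocyclohexa-1,5-dien-1-yl)methyl]-3,5-dihydroxy-6,6-dimethylcyclohexa-2,4-dien-1-one | CCCC(=O)C1=C(O)C(CC2=C(O)C(C)(C)C(=O)C(C(C)=O)=C2O)=C(O)C(C)(C)C1=O | target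

Total step count: 9.
Longest linear sequence: 6 steps (steps 1, 2, 5, 6, 8, 9; the branch through steps 3 and 4 is equally long).

Steps most likely to fail

Step 8 (proposed new method). The acyl group lowers the nucleophilicity of the ynol ether, so capture of the vinylketene may be too slow. The vinylketene would then re-close or be lost through a 1,5-hydrogen shift from a terminal methyl group. The ethyl ynol ether may also fragment by retro-ene loss of ethylene at the temperature needed to open the alkoxy-stabilised cyclobutenone. The fallback uses known chemistry and gives up the annulation; it sets out from Mannich base 3. Commercial 2,4,6-trihydroxybutyrophenone F1 would be C-dimethylated (MeI, NaOMe, MeOH, as in step 1) to butyrylfilicinic acid F2. Heating 3 with an excess of F2 in MeCN should release methylidene trione 9, which the free ring carbon of F2 captures in a Michael addition. This is the established route to unsymmetrical methylene-bis(acylfilicinic acids) and comes back to the route at 20.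

Step 5. The methylidene trione may be captured by 2 regenerated through retro-Mannich equilibration, which would give the symmetrical dimer. The liberated amine may also open the strained 1,3-dione, or the four-membered enol may be too weak a carbon nucleophile. The fallback reverses the roles of the partners and sets out from 8. Aminomethylation with Eschenmoser's salt would give 2-[(dimethylamino)methyl]-3-hydroxy-4,4-dimethylcyclobut-2-en-1-one F3. Warmed with an excess of 2, F3 should release 2,2-dimethyl-4-methylidenecyclobutane-1,3-dione F4, which 2 captures at C4 in its proven role as the carbon nucleophile. This comes back to the route at 10.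

Step 6. Ethylation may occur on carbon (at the bridge-bearing carbon or at C2 of the four-membered ring), and etherification of the hydrogen-bonded enol next to the acetyl group may stay incomplete. The fallback replaces enolate alkylation by a Mitsunobu etherification and sets out from 10. With EtOH, PPh3 and DIAD in THF the acidic enols are deprotonated only as ion pairs with the ethoxyphosphonium ion, which should direct ethyl transfer to oxygen under neutral conditions. This comes back to the route at 11 and makes no new compound (entry F0).

Further compounds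
F1 | step 8 | 2,4,6-trihydroxybutyrophenone | CCCC(=O)c1c(O)cc(O)cc1O
F2 | step 8 | butyrylfilicinic acid (2-butanoyl-3,5-dihydroxy-6,6-dimethylcyclohexa-2,4-dien-1-one) | CCCC(=O)C1=C(O)C=C(O)C(C)(C)C1=O
F3 | step 5 | 2-[(dimethylamino)methyl]-3-hydroxy-4,4-dimethylcyclobut-2-en-1-one | CN(C)CC1=C(O)C(C)(C)C1=O
F4 | step 5 | 2,2-dimethyl-4-methylidenecyclobutane-1,3-dione | C=C1C(=O)C(C)(C)C1=O
F0 | step 6 | none | none
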